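**Retrosynthetic overview**
- Last bond: C5–CH2, made by [4+2] cycloaddition of an o-quinone methide (from a phenolic Mannich base of the dihydroisocoumarin) onto the C4a=C5 bond of the free isochromenone diol, followed by retro-oxa-Michael opening.
- Dihydroisocoumarin half: the arene ring is built first by Diels–Alder cycloaddition of a 1,3-bis(silyloxy)diene with a 5-hydroxy-2-ynoate from (S)-propylene oxide; the lactone ring closes second; C7 is then aminomethylated.
- Isochromenone half: the carbocycle is bought as (S)-carvone; the trans-7,8-diol is set by epoxidation and hydrolysis under control of the isopropenyl-bearing centre, which is then excised.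
- The pyran ring of that half closes last: β-propynylation, γ-formylation, 6-endo oxa-cyclisation.
- Ring order: arene → lactone; (carbocycle bought) → pyran; union.

Assumption: the target SMILES is read as (7R,8S) in the isochromenone half and (3S) in the lactone half; ethyl propiolate, (S)-propylene oxide, methyl 3-oxopentanoate and (S)-(+)-carvone are the commercial starting materials.

**Route**

Step 1
Reactants: 1 ethyl propiolate; 2 (S)-propylene oxide [(2S)-2-methyloxirane]
Product: 4 ethyl (5S)-5-hydroxyhex-2-ynoate, via lithium acetylide 3 (not isolated)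
Conditions: n-BuLi, THF, −78 °C; BF3·OEt2, then 2, −78 °C; aq. NH4Cl
Reagents that add atoms: none
Why: BF3-promoted SN2 opening of the epoxide at its CH2 terminus by the lithium acetylide (Yamaguchi–Hirao alkynylation) does not touch the purchased stereocentre, so the carbinol stays (S).

Step 2
Reactants: 5 methyl 3-oxopentanoate
Product: 6 1-methoxy-1,3-bis[(trimethylsilyl)oxy]penta-1,3-diene (E/Z mixture)
Conditions: TMSOTf (2.2 equiv), Et3N (2.5 equiv), Et2O, 0 °C → rt
Reagents that add atoms: trimethylsilyl trifluoromethanesulfonate, C[Si](C)(C)OS(=O)(=O)C(F)(F)F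
Why: Double soft enolisation and O-silylation (Simchen conditions) turns the β-keto ester into a Chan-type bis(silyloxy)diene whose terminal methyl becomes the arene C5 methyl.

Step 3
Reactants: 4 ethyl (5S)-5-hydroxyhex-2-ynoate; 6 1-methoxy-1,3-bis[(trimethylsilyl)oxy]penta-1,3-diene
Product: 9 (3S)-6,8-dihydroxy-3,5-dimethyl-3,4-dihydro-1H-isochromen-1-one, via Diels–Alder cycloadduct 7 (not isolated), via hydroxy ester 8 (not isolated)
Conditions: 6 (2.5 equiv), toluene, 110 °C, sealed tube; then 1 M HCl, THF, rt; then TsOH·H2O (cat.), toluene, 80 °C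
Reagents that add atoms: none
Why: A regioselective Diels–Alder cycloaddition (nucleophilic methyl-bearing diene terminus to the β-carbon of the ynoate) builds the six-membered ring, which aromatises by loss of methanol and desilylation, and acid-catalysed lactonisation then closes the dihydroisocoumarin with the (S) centre untouched.

Step 4
Reactants: 9 (3S)-6,8-dihydroxy-3,5-dimethyl-3,4-dihydro-1H-isochromen-1-one
Product: 10 (3S)-7-[(dimethylamino)methyl]-6,8-dihydroxy-3,5-dimethyl-3,4-dihydro-1H-isochromen-1-one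
Conditions: Me2NH (40% aq.), CH2O (37% aq.), EtOH, rt
Reagents that add atoms: formaldehyde, C=O; dimethylamine, CNC
Why: Mannich aminomethylation can only occur at C7, the one free ring position, which is ortho to both phenols.

Step 5
Reactants: 11 (S)-(+)-carvone [(5S)-2-methyl-5-(prop-1-en-2-yl)cyclohex-2-en-1-one]
Product: 12 (1S,4S,6S)-1-methyl-4-(prop-1-en-2-yl)-7-oxabicyclo[4.1.0]heptan-2-one (oxirane trans to isopropenyl)
Conditions: H2O2 (30% aq.), NaOH (cat.), MeOH, 0 °C
Reagents that add atoms: hydrogen peroxide, OO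
Why: In this Weitz–Scheffer nucleophilic epoxidation the hydroperoxide adds axially to the enone face anti to the isopropenyl group, so the purchased centre sets both oxirane carbons as a single trans epoxide.

Step 6
Reactants: 12 (1S,4S,6S)-1-methyl-4-(prop-1-en-2-yl)-7-oxabicyclo[4.1.0]heptan-2-one
Product: 13 (2R,3S,5S)-2,3-dihydroxy-2-methyl-5-(prop-1-en-2-yl)cyclohexan-1-one
Conditions: HClO4 (0.5 M aq.), THF, rt
Reagents that add atoms: water, O
Why: Acid-catalysed trans-diaxial (Fürst–Plattner) epoxide opening by water at the tertiary C2, the regiochemistry known for HCl opening of this oxide, inverts C2 and retains C3 to give the (2R,3S) trans-diol.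

Step 7
Reactants: 13 (2R,3S,5S)-2,3-dihydroxy-2-methyl-5-(prop-1-en-2-yl)cyclohexan-1-one
Product: 14 (2R,3S,5S)-3-[(tert-butyldimethylsilyl)oxy]-2-hydroxy-2-methyl-5-(prop-1-en-2-yl)cyclohexan-1-one
Conditions: TBSOTf (1.1 equiv), 2,6-lutidine, CH2Cl2, −78 → −20 °C
Reagents that add atoms: tert-butyldimethylsilyl trifluoromethanesulfonate, CC(C)(C)[Si](C)(C)OS(=O)(=O)C(F)(F)F
Why: Silyl ether formation selects the secondary hydroxyl over the hindered, hydrogen-bonded tertiary α-ketol hydroxyl.

Step 8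
Reactants: 14 (2R,3S,5S)-3-[(tert-butyldimethylsilyl)oxy]-2-hydroxy-2-methyl-5-(prop-1-en-2-yl)cyclohexan-1-one
Product: 16 (5S,6R)-5-[(tert-butyldimethylsilyl)oxy]-6-hydroxy-6-methylcyclohex-2-en-1-one, via methoxy hydroperoxide 15 (not isolated)
Conditions: O3, CH2Cl2–MeOH, −78 °C; then Cu(OAc)2·H2O, FeSO4·7H2O, −78 °C → rt
Reagents that add atoms: none
Why: Criegee ozonolysis in methanol followed by Schreiber's iron/copper-mediated radical fragmentation (dealkenylation) excises the isopropenyl group and leaves the conjugated enone, removing the controlling centre after it has done its work.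

Step 9
Reactants: 16 (5S,6R)-5-[(tert-butyldimethylsilyl)oxy]-6-hydroxy-6-methylcyclohex-2-en-1-one
Product: 18 (2R,3S)-3-[(tert-butyldimethylsilyl)oxy]-2-hydroxy-2-methyl-5-(prop-1-yn-1-yl)cyclohexan-1-one (C5 epimers), via silyl enol ether 17 (not isolated)
Conditions: CH3C≡CMgBr (2.3 equiv), ZnBr2, THF, 0 °C; then 16, TMSOTf, −40 °C; 1 M HCl work-up
Reagents that add atoms: prop-1-ynylmagnesium bromide, CC#C[Mg]Br
Why: Silyl triflate-promoted conjugate addition of the alkynylzinc reagent places the propynyl group on the β-carbon, and the new centre is erased in the next step so its configuration does not matter.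

Step 10
Reactants: 18 (2R,3S)-3-[(tert-butyldimethylsilyl)oxy]-2-hydroxy-2-methyl-5-(prop-1-yn-1-yl)cyclohexan-1-one
Product: 19 (5S,6R)-5-[(tert-butyldimethylsilyl)oxy]-6-hydroxy-6-methyl-3-(prop-1-yn-1-yl)cyclohex-2-en-1-one
Conditions: IBX (2 equiv), DMSO–fluorobenzene, 70 °C
Reagents that add atoms: none
Why: IBX dehydrogenation of the ketone is regiospecific because the other α-carbon is quaternary, so only the enone conjugated to the alkyne can form.

Step 11
Reactants: 19 (5S,6R)-5-[(tert-butyldimethylsilyl)oxy]-6-hydroxy-6-methyl-3-(prop-1-yn-1-yl)cyclohex-2-en-1-one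
Product: 20 (5S,6R)-5-[(tert-butyldimethylsilyl)oxy]-4-[(dimethylamino)methylidene]-6-hydroxy-6-methyl-3-(prop-1-yn-1-yl)cyclohex-2-en-1-one
Conditions: t-BuOCH(NMe2)2 (3 equiv), toluene, 70 °C
Reagents that add atoms: tert-butoxybis(dimethylamino)methane, CN(C)C(OC(C)(C)C)N(C)C
Why: Bredereck aminomethylenation takes place at the vinylogous γ-CH2, the only acidic ring position since the α'-carbon is quaternary, and installs the future C1 as a stable dienaminone.

Step 12
Reactants: 20 (5S,6R)-5-[(tert-butyldimethylsilyl)oxy]-4-[(dimethylamino)methylidene]-6-hydroxy-6-methyl-3-(prop-1-yn-1-yl)cyclohex-2-en-1-one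
Product: 23 (7R,8S)-7,8-dihydroxy-3,7-dimethyl-7,8-dihydro-6H-isochromen-6-one, via hydroxymethylene enynone 21 (not isolated), via silylated isochromenone 22 (not isolated)
Conditions: AcOH–H2O–THF, AgOTf (5 mol %), rt; then HF·pyridine, THF, 0 °C; aq. NaHCO3
Reagents that add atoms: water, O
Why: Enaminone hydrolysis gives the hydroxymethylene enol, which closes the pyran by silver-catalysed 6-endo-dig oxa-cyclisation onto the ynenone (a 1,6-conjugate addition), and fluoride desilylation cleaves only the Si–O bond so both stereocentres are retained.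

Step 13
Reactants: 10 (3S)-7-[(dimethylamino)methyl]-6,8-dihydroxy-3,5-dimethyl-3,4-dihydro-1H-isochromen-1-one; 23 (7R,8S)-7,8-dihydroxy-3,7-dimethyl-7,8-dihydro-6H-isochromen-6-one
Product: 26 (7R,8S)-5-{[(3S)-6,8-dihydroxy-3,5-dimethyl-1-oxo-3,4-dihydro-1H-isochromen-7-yl]methyl}-7,8-dihydroxy-3,7-dimethyl-7,8-dihydro-6H-isochromen-6-one (CNP0356349.2), via o-quinone methide 24 (not isolated), via chroman cycloadduct 25 (not isolated)
Conditions: 10 (1.2 equiv), 1,4-dioxane, 100 °C, N2 stream
Reagents that add atoms: none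
Why: Thermal loss of dimethylamine gives the o-quinone methide, which adds to the electron-rich C4a=C5 bond in an inverse-electron-demand hetero-Diels–Alder cycloaddition, and the labile chroman ketal opens by retro-oxa-Michael elimination to restore the chromophore and the phenol without touching any of the three stereocentres.

**Compound list**

1 | ethyl propiolate (ethyl prop-2-ynoate) | CCOC(=O)C#C | starting material
2 | (S)-propylene oxide, (2S)-2-methyloxirane | C[C@H]1CO1 | starting material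
3 | ethyl 3-lithioprop-2-ynoate | CCOC(=O)C#C[Li] | intermediate
4 | ethyl (5S)-5-hydroxyhex-2-ynoate | CCOC(=O)C#CC[C@H](C)O | intermediate
5 | methyl 3-oxopentanoate | CCC(=O)CC(=O)OC | starting material
6 | 1-methoxy-1,3-bis[(trimethylsilyl)oxy]penta-1,3-diene (E/Z mixture) | CC=C(O[Si](C)(C)C)C=C(OC)O[Si](C)(C)C | intermediate
7 | ethyl 2-[(2S)-2-hydroxypropyl]-6-methoxy-3-methyl-4,6-bis[(trimethylsilyl)oxy]cyclohexa-1,4-diene-1-carboxylate (C3/C6 diastereomers) | CCOC(=O)C1=C(C[C@H](C)O)C(C)C(O[Si](C)(C)C)=CC1(OC)O[Si](C)(C)C | intermediate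
8 | ethyl 2,4-dihydroxy-6-[(2S)-2-hydroxypropyl]-5-methylbenzoate | CCOC(=O)c1c(O)cc(O)c(C)c1C[C@H](C)O | intermediate
9 | (3S)-6,8-dihydroxy-3,5-dimethyl-3,4-dihydro-1H-isochromen-1-one | O=C1O[C@@H](C)Cc2c(C)c(O)cc(O)c12 | intermediate
10 | (3S)-7-[(dimethylamino)methyl]-6,8-dihydroxy-3,5-dimethyl-3,4-dihydro-1H-isochromen-1-one | O=C1O[C@@H](C)Cc2c(C)c(O)c(CN(C)C)c(O)c12 | intermediate
11 | (S)-(+)-carvone, (5S)-2-methyl-5-(prop-1-en-2-yl)cyclohex-2-en-1-one | CC1=CC[C@@H](CC1=O)C(C)=C | starting material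
12 | (1S,4S,6S)-1-methyl-4-(prop-1-en-2-yl)-7-oxabicyclo[4.1.0]heptan-2-one (oxirane trans to isopropenyl) | O=C1[C@@]2(C)O[C@H]2C[C@H](C(C)=C)C1 | intermediate
13 | (2R,3S,5S)-2,3-dihydroxy-2-methyl-5-(prop-1-en-2-yl)cyclohexan-1-one | O=C1[C@](C)(O)[C@@H](O)C[C@H](C(C)=C)C1 | intermediate
14 | (2R,3S,5S)-3-[(tert-butyldimethylsilyl)oxy]-2-hydroxy-2-methyl-5-(prop-1-en-2-yl)cyclohexan-1-one | O=C1[C@](C)(O)[C@@H](O[Si](C)(C)C(C)(C)C)C[C@H](C(C)=C)C1 | intermediate
15 | (2R,3S,5S)-3-[(tert-butyldimethylsilyl)oxy]-5-(1-hydroperoxy-1-methoxyethyl)-2-hydroxy-2-methylcyclohexan-1-one (side-chain epimers) | O=C1[C@](C)(O)[C@@H](O[Si](C)(C)C(C)(C)C)C[C@H](C(C)(OC)OO)C1 | intermediate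
16 | (5S,6R)-5-[(tert-butyldimethylsilyl)oxy]-6-hydroxy-6-methylcyclohex-2-en-1-one | C1=CC(=O)[C@](C)(O)[C@@H](O[Si](C)(C)C(C)(C)C)C1 | intermediate
17 | (1R,6S)-6-[(tert-butyldimethylsilyl)oxy]-1-methyl-4-(prop-1-yn-1-yl)-2-[(trimethylsilyl)oxy]cyclohex-2-en-1-ol (C4 epimers; tertiary OH drawn free) | CC#CC1C=C(O[Si](C)(C)C)[C@](C)(O)[C@@H](O[Si](C)(C)C(C)(C)C)C1 | intermediate
18 | (2R,3S)-3-[(tert-butyldimethylsilyl)oxy]-2-hydroxy-2-methyl-5-(prop-1-yn-1-yl)cyclohexan-1-one (C5 epimers) | CC#CC1CC(=O)[C@](C)(O)[C@@H](O[Si](C)(C)C(C)(C)C)C1 | intermediate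
19 | (5S,6R)-5-[(tert-butyldimethylsilyl)oxy]-6-hydroxy-6-methyl-3-(prop-1-yn-1-yl)cyclohex-2-en-1-one | CC#CC1=CC(=O)[C@](C)(O)[C@@H](O[Si](C)(C)C(C)(C)C)C1 | intermediate
20 | (5S,6R)-5-[(tert-butyldimethylsilyl)oxy]-4-[(dimethylamino)methylidene]-6-hydroxy-6-methyl-3-(prop-1-yn-1-yl)cyclohex-2-en-1-one (enamine geometry not fixed) | CC#CC1=CC(=O)[C@](C)(O)[C@@H](O[Si](C)(C)C(C)(C)C)C1=CN(C)C | intermediate
21 | (5S,6R)-5-[(tert-butyldimethylsilyl)oxy]-6-hydroxy-4-(hydroxymethylidene)-6-methyl-3-(prop-1-yn-1-yl)cyclohex-2-en-1-one | CC#CC1=CC(=O)[C@](C)(O)[C@@H](O[Si](C)(C)C(C)(C)C)C1=CO | intermediate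
22 | (7R,8S)-8-[(tert-butyldimethylsilyl)oxy]-7-hydroxy-3,7-dimethyl-7,8-dihydro-6H-isochromen-6-one | CC1=CC2=CC(=O)[C@](C)(O)[C@@H](O[Si](C)(C)C(C)(C)C)C2=CO1 | intermediate
23 | (7R,8S)-7,8-dihydroxy-3,7-dimethyl-7,8-dihydro-6H-isochromen-6-one | CC1=CC2=CC(=O)[C@](C)(O)[C@@H](O)C2=CO1 | intermediate
24 | (3S)-8-hydroxy-3,5-dimethyl-7-methylidene-3,4-dihydro-1H-isochromene-1,6(7H)-dione (o-quinone methide) | C=C1C(=O)C(C)=C2C[C@H](C)OC(=O)C2=C1O | intermediate
25 | chroman [4+2] adduct of 24 and 23: aryl O6 bonded to C4a and the CH2 bonded to C5 of the isochromenone, (7R,8S) and (3S) centres unchanged, C4a/C5 not fixed | CC1=CC23Oc4c(C)c5C[C@H](C)OC(=O)c5c(O)c4CC2C(=O)[C@](C)(O)[C@@H](O)C3=CO1 | intermediate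
26 | (7R,8S)-5-{[(3S)-6,8-dihydroxy-3,5-dimethyl-1-oxo-3,4-dihydro-1H-isochromen-7-yl]methyl}-7,8-dihydroxy-3,7-dimethyl-7,8-dihydro-6H-isochromen-6-one | CC1=CC2=C(Cc3c(O)c(C)c4c(c3O)C(=O)O[C@@H](C)C4)C(=O)[C@](C)(O)[C@@H](O)C2=CO1 | target

**Step count and risks**

Total steps: 13. Longest linear sequence: 9 steps (11 → 26, steps 5 to 13).

Step 6 is the first risk, because the regiochemistry of water attack decides which enantiomeric diol series is formed, and the α,β-epoxy ketone could also rearrange. The fallback sets out from 11 and reaches the same diol by a path where stereoelectronic and electronic preferences agree. Luche reduction (NaBH4, CeCl3·7H2O, MeOH, −78 °C) gives cis-carveol F1. Hydroxyl-directed epoxidation (VO(acac)2, t-BuOOH, CH2Cl2) gives the syn-epoxy alcohol F2. Dess–Martin oxidation gives the cis-epoxy ketone F3, the oxirane now syn to the isopropenyl group. Aqueous HClO4 then opens it trans-diaxially at the secondary C3, remote from the carbonyl, and the route is rejoined at 13.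

Step 11 is the second risk, because the γ-condensation may be slow and the intermediate dienolate can expel the β-silyloxy group. The fallback sets out from 19 and avoids a free carbanion. TMSOTf and Et3N give the bis(trimethylsilyl) dienol ether F4. A vinylogous Mukaiyama reaction with HC(OMe)3 and BF3·OEt2 at the γ-carbon gives the γ-(dimethoxymethyl) enynone F5. The aqueous acid of step 12 unmasks it to the hydroxymethylene compound, so the route is rejoined at 21.

Step 13 is the third risk, because the liberated amine and the heat may damage the isochromenone, and the o-quinone methide may oligomerise. The fallback sets out from 9 and uses a reductive alkylation instead. Duff formylation (hexamethylenetetramine, TFA, then aqueous acid) gives the 7-carbaldehyde F6. Condensation with 23 at C5 under ethylenediammonium diacetate catalysis gives the quinone methide F7, which a Hantzsch ester reduces in the same pot by hydride transfer. This comes back to the route at 26.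

**Further compounds**

F1 | step 6 | (1S,5S)-2-methyl-5-(prop-1-en-2-yl)cyclohex-2-en-1-ol (cis-carveol) | O[C@@H]1C(C)=CC[C@H](C(C)=C)C1
F2 | step 6 | 2,3-epoxide of cis-carveol F1 with the oxirane syn to the hydroxyl and isopropenyl groups | O[C@@H]1[C@]2(C)O[C@@H]2C[C@H](C(C)=C)C1
F3 | step 6 | (1R,4S,6R)-1-methyl-4-(prop-1-en-2-yl)-7-oxabicyclo[4.1.0]heptan-2-one (oxirane cis to isopropenyl) | O=C1[C@]2(C)O[C@@H]2C[C@H](C(C)=C)C1
F4 | step 11 | bis(trimethylsilyl) dienol ether of 19 (TMS on the dienol oxygen and on the tertiary oxygen, TBS ether retained) | CC#CC1=C[C@H](O[Si](C)(C)C(C)(C)C)[C@@](C)(O[Si](C)(C)C)C(O[Si](C)(C)C)=C1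
F5 | step 11 | (5S,6R)-5-[(tert-butyldimethylsilyl)oxy]-4-(dimethoxymethyl)-6-hydroxy-6-methyl-3-(prop-1-yn-1-yl)cyclohex-2-en-1-one (C4 epimers) | CC#CC1=CC(=O)[C@](C)(O)[C@@H](O[Si](C)(C)C(C)(C)C)C1C(OC)OC
F6 | step 13 | (3S)-6,8-dihydroxy-3,5-dimethyl-1-oxo-3,4-dihydro-1H-isochromene-7-carbaldehyde | O=Cc1c(O)c(C)c2C[C@H](C)OC(=O)c2c1O
F7 | step 13 | quinone methide from F6 and 23 (exocyclic CH= joining C7 of the lactone half to C5 of the isochromenone, geometry not fixed) | CC1=CC2=C(C=C3C(=O)C(C)=C4C[C@H](C)OC(=O)C4=C3O)C(=O)[C@](C)(O)[C@@H](O)C2=CO1
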